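**Assumption:** the target is achiral (no stereocentre, no stereogenic double bond). Compounds 1, 4, 5 and 10 are taken as commercially available.

**Ring numbering used throughout:** ring A (the phenol-derived ring) has C1 (CO2Me), C2 (OH), C3 (Me), C4 (O of the depside ester), C5 (Me), C6 (Me). Ring B (the acyl ring) has C1' (ester carbonyl carbon attached), C2' (OMe), C3' (Me), C4' (OH), C5' (Cl), C6' (Me).

## The problem

The target is a depside of two hexasubstituted benzene rings with no stereocentre, so the whole task is regiochemical. The central ester joins a benzoyl carbon flanked by OMe and Me (C2', C6') to a phenolic oxygen flanked by two methyl groups (C3, C5), which is about the most hindered acyl transfer an aryl ester can demand. Ring B carries its oxygens the "wrong" way round: the hydroxyl ortho to the carbonyl (C2') is methylated while the normally more reactive para hydroxyl (C4') is free. Ring A needs the opposite: the non-chelated C4 oxygen acylated and the chelated C2 hydroxyl free. The aryl ester is an activated ester and will not survive alkoxide, hydroxide or amines at elevated temperature. The phenols are electron-rich and prone to over-halogenation, and the aryl chloride is at risk under hydrogenolysis.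

The feature that opens a ring-forming solution is the sequence C4'(OH)–C3'(Me)–C2'(OMe)–C1'(CO2Ar)–C6'(Me)–C5' of ring B. C4' is a ketene carbonyl carbon, C3'/C2' are the two carbons of 1-methoxyprop-1-yne, and C1'–C6'–C5' is the α-carbon and vinyl group of an ester-substituted vinylketene. A Danheiser benzannulation would therefore deliver the methyl ether, the free hydroxyl and the ester in their correct places without any differentiation step. C5' is also the only aromatic C–H left in the whole molecule once ring B is made, which makes a final chlorination regiochemically unambiguous.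

## Retrosynthesis

**18 ⇒ 17.** The C5'–Cl bond is cut first. In des-chloro depside 17 the carbon C5' is the single unsubstituted aromatic position of the molecule, ortho to the free C4' hydroxyl and para to the C2' methoxy group. The forward reaction only has to be a mild electrophilic chlorination that stops at one equivalent. Removing chlorine also simplifies the three-carbon unit needed for ring B to a plain methacryloyl group.

**17 ⇒ 9 + 12 (key disconnection).** Ring B is taken apart at C3'–C4', C1'–C2' and C4'–C5'. This gives 1-methoxyprop-1-yne 12 and the vinylketene 13, which is written back to the diazo β-ketoester 9 (Wolff rearrangement). Other cuts through ring B would leave the O-methyl/O-H differentiation or the hindered acyl transfer unsolved. This cut places the ester on the open-chain partner, so the depside C–O bond already exists before ring B does. The precursor 9 is an acyclic acyl unit on ring A, and 12 is a four-carbon ynol ether. The forward step must give regioselective [2+2] addition of 12 to ketene 13, opening of cyclobutenone 14 to dienylketene 15, six-electron closure to 16 and enolization to 17.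

**9 ⇒ 8 ⇒ 3 + 6.** The diazo group is removed (diazo transfer in the forward sense) to give aryl β-ketoester 8. The aryl ester C–O bond of 8 is then cut to phenol 3 and methacryloylketene 7, generated from acyl Meldrum's acid 6. The hindered C4 oxygen is thus acylated by a small, linear ketene through a cyclic transition state, not by a 2,6-disubstituted benzoyl electrophile. The forward reaction must select the free C4 hydroxyl over the C2 hydroxyl, which is hydrogen-bonded to the methyl ester.

**3 ⇒ 2 ⇒ 1.** The C5 methyl group of ring A is traced to a formyl group (aldehyde 2) and then to hydrogen. This leads to commercial methyl 2,4-dihydroxy-3,6-dimethylbenzoate 1, whose only free ring position is C5. Formylation and deoxygenation are both routine on this ring type.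

**6 ⇒ 4 + 5; 12 ⇒ 10.** Acyl Meldrum's acid 6 comes from Meldrum's acid 4 and methacryloyl chloride 5. Ynol ether 12 comes from 2-chloro-1,1-dimethoxyethane 10 by double elimination to sodium methoxyacetylide 11 and C-methylation.

## Roads not taken

**Alternative 1:** the obvious cut is the depside ester bond itself. Acid A1 (4-(benzyloxy)-5-chloro-2-methoxy-3,6-dimethylbenzoic acid) would be made from 1 by chlorination, 4-O-benzylation, 2-O-methylation and forcing saponification. It would be coupled with phenol 3 (trifluoroacetic anhydride) to protected depside A2, followed by debenzylation.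
- This is well precedented and about as long as the chosen route, so the chosen plan does not win on step count.
- Its weaknesses are structural: four functional-group and protecting-group operations only to invert the natural O-reactivity of ring B; a coupling between two di-ortho-substituted partners; and removal of a benzyl ether beside an aryl chloride.
- The chosen plan needs no protecting group and gets the O-pattern from the ring construction. Alternative 1 is kept as the fallback.

**Alternative 2:** ring B could be built on ring A by a polyketide-type aromatization. Diketo-dioxinone A3 would be thermolysed with phenol 3 to an aryl triketo-ester, and aldol condensation/dehydration would give the 2',4'-dihydroxy depside A4.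
- Ester formation by ketene capture is shared with the chosen plan.
- A4 has three free phenols, and the one to be methylated (C2', chelated) is the least reactive. Protection, methylation and deprotection would have to follow.
- A3 itself needs several steps. The ynol ether of the chosen plan brings the O-methyl group in already attached.

**Alternative 3:** the same benzannulation could be run on ring A instead. Ynol ester A5 (the prop-1-ynyl ester of acid A1) would react with the vinylketene from diazo ketone A6 to give A2, forming ring A and the depside C–O bond at once.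
- Alkynyl carboxylates are acyl donors and far weaker ketenophiles than ynol ethers.
- Making A5 from a di-ortho-substituted carboxylate has no precedent.
- Ring B would still have to be made classically with all its protecting-group steps. This gives two unknown steps and no saving.

Key step: step 7

## Route

**Step 1**
Reactants: 1 methyl 2,4-dihydroxy-3,6-dimethylbenzoate
Product: 2 methyl 5-formyl-2,4-dihydroxy-3,6-dimethylbenzoate
Conditions: Cl2CHOMe, TiCl4 (2.5 equiv), CH2Cl2, −10 °C to rt; then aq. HCl
Reagents that add atoms: dichloromethyl methyl ether COC(Cl)Cl (formyl carbon); water O (formyl oxygen, on hydrolysis of the α-chloro ether)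
Why: Rieche formylation; C5 is the only free ring position and is ortho to the titanium-bound C4 phenoxide, so no regiochemical choice exists.

**Step 2**
Reactants: 2 methyl 5-formyl-2,4-dihydroxy-3,6-dimethylbenzoate
Product: 3 methyl 2,4-dihydroxy-3,5,6-trimethylbenzoate
Conditions: Et3SiH (3 equiv), CF3CO2H, CH2Cl2, 0 °C to rt
Reagents that add atoms: none
Why: Ionic hydrogenation of an ortho/para-hydroxybenzaldehyde to the methylarene through a hydroxy-stabilized benzylic cation (quinone methide type); the ring is fully substituted, so diarylmethane formation is excluded and the ester is inert.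

**Step 3**
Reactants: 4 2,2-dimethyl-1,3-dioxane-4,6-dione (Meldrum's acid); 5 methacryloyl chloride
Product: 6 5-(1-hydroxy-2-methylprop-2-en-1-ylidene)-2,2-dimethyl-1,3-dioxane-4,6-dione
Conditions: pyridine (2 equiv), CH2Cl2, 0 °C to rt
Reagents that add atoms: none
Why: Standard C-acylation of Meldrum's acid by an acid chloride; the α-methyl group of the methacryloyl unit slows conjugate addition, and the product is used without storage.

**Step 4**
Reactants: 3 methyl 2,4-dihydroxy-3,5,6-trimethylbenzoate; 6 5-(1-hydroxy-2-methylprop-2-en-1-ylidene)-2,2-dimethyl-1,3-dioxane-4,6-dione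
Product: 8 3-hydroxy-4-(methoxycarbonyl)-2,5,6-trimethylphenyl 4-methyl-3-oxopent-4-enoate, via methacryloylketene 7 (not isolated)
Conditions: toluene, 90 °C
Reagents that add atoms: none
Why: Thermal fragmentation of the acyl Meldrum's acid gives acylketene 7, which adds the phenol through a planar six-membered transition state with little steric demand; the C4 hydroxyl reacts in preference to the C2 hydroxyl, which is tied up in a hydrogen bond to the ester carbonyl.

**Step 5**
Reactants: 8 3-hydroxy-4-(methoxycarbonyl)-2,5,6-trimethylphenyl 4-methyl-3-oxopent-4-enoate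
Product: 9 3-hydroxy-4-(methoxycarbonyl)-2,5,6-trimethylphenyl 2-diazo-4-methyl-3-oxopent-4-enoate
Conditions: 4-acetamidobenzenesulfonyl azide, Et3N, MeCN, 0 °C to rt
Reagents that add atoms: 4-acetamidobenzenesulfonyl azide CC(=O)Nc1ccc(cc1)S(=O)(=O)N=[N+]=[N-]
Why: Regitz diazo transfer to the doubly activated methylene of a β-ketoester; ring A has no free position for azo coupling and the low temperature keeps the aryl ester intact.

**Step 6**
Reactants: 10 2-chloro-1,1-dimethoxyethane
Product: 12 1-methoxyprop-1-yne, via sodium methoxyacetylide 11 (not isolated)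
Conditions: NaNH2 (3 equiv), liq. NH3, −33 °C; then MeI
Reagents that add atoms: iodomethane CI
Why: Classical double elimination (HCl, then MeOH) of a chloroacetal to the alkoxyacetylide and C-alkylation of the acetylide in liquid ammonia; the volatile product is distilled and used as a solution.

**Step 7**
Reactants: 9 3-hydroxy-4-(methoxycarbonyl)-2,5,6-trimethylphenyl 2-diazo-4-methyl-3-oxopent-4-enoate; 12 1-methoxyprop-1-yne
Product: 17 3-hydroxy-4-(methoxycarbonyl)-2,5,6-trimethylphenyl 4-hydroxy-2-methoxy-3,6-dimethylbenzoate, via vinylketene 13 (not isolated), via vinylcyclobutenone 14 (not isolated), via dienylketene 15 (not isolated), via cyclohexadienone 16 (not isolated)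
Conditions: 12 (4 equiv), hν (365 nm), ClCH2CH2Cl, rt; then 80 °C
Reagents that add atoms: none
Why: Proposed new method: a 2-diazo-3-oxo-4-enoate has not been used as the vinylketene source of a Danheiser benzannulation, the closest known reaction type being the photochemical Wolff rearrangement/benzannulation of α,β-unsaturated α'-diazo ketones with alkoxy- and siloxyalkynes. Light-induced loss of N2 from 9 with 1,2-shift of the isopropenyl group (the ketone substituent migrates, not the aryloxy group) gives the ester-substituted vinylketene 13. The nucleophilic methyl-bearing carbon of 12 attacks the ketene carbonyl carbon and the zwitterion closes by C–C bond formation to the four-membered ring of 14, a formal [2+2] cycloaddition whose regiochemistry is fixed by the polarity of the ynol ether and which places OMe on the carbon next to the ester-bearing carbon. Reversible conrotatory four-electron opening of 14 gives dienylketene 15, and ring B is closed by a thermal disrotatory six-electron electrocyclization that joins the ketene carbon (C4') to the CH2 terminus (C5'); enolization of 16 is the irreversible, aromatizing step. No stereocentre survives, since 14 is racemic and its quaternary carbon becomes sp2. The step needs C-closure of the zwitterion in preference to O-closure onto the ester carbonyl (a 4-pyranone), and it needs 14 to open with the isopropenyl group turned inward, because the other rotamer could close through the ester oxygen to a 6-aryloxy-2-pyranone. The aryl ester carbonyl oxygen is a weak nucleophile, the ring opening is reversible, and only the carbocyclic path ends in a benzene ring, which should draw the material that way. The excess of 12 is meant to outrun capture of ketene 13 by the chelated C2 hydroxyl of ring A or by the product phenol, and 365 nm light is chosen to excite the diazo chromophore while sparing the aryl ester from photo-Fries rearrangement.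

**Step 8**
Reactants: 17 3-hydroxy-4-(methoxycarbonyl)-2,5,6-trimethylphenyl 4-hydroxy-2-methoxy-3,6-dimethylbenzoate
Product: 18 3-hydroxy-4-(methoxycarbonyl)-2,5,6-trimethylphenyl 5-chloro-4-hydroxy-2-methoxy-3,6-dimethylbenzoate (CNP0121273.0)
Conditions: NCS (1.0 equiv), DMF, 0 °C to rt
Reagents that add atoms: N-chlorosuccinimide ClN1C(=O)CCC1=O
Why: Electrophilic aromatic chlorination at C5', the only aromatic C–H in the molecule, activated by the ortho hydroxyl and the para methoxy group; ring A is fully substituted and its phenol is deactivated by chelation to the ester.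

## Compound list

1 | methyl 2,4-dihydroxy-3,6-dimethylbenzoate | COC(=O)c1c(C)cc(O)c(C)c1O | starting material
2 | methyl 5-formyl-2,4-dihydroxy-3,6-dimethylbenzoate | COC(=O)c1c(C)c(C=O)c(O)c(C)c1O | intermediate
3 | methyl 2,4-dihydroxy-3,5,6-trimethylbenzoate | COC(=O)c1c(C)c(C)c(O)c(C)c1O | intermediate
4 | 2,2-dimethyl-1,3-dioxane-4,6-dione (Meldrum's acid) | CC1(C)OC(=O)CC(=O)O1 | starting material
5 | methacryloyl chloride (2-methylprop-2-enoyl chloride) | CC(=C)C(Cl)=O | starting material
6 | 5-(1-hydroxy-2-methylprop-2-en-1-ylidene)-2,2-dimethyl-1,3-dioxane-4,6-dione | CC(=C)C(O)=C1C(=O)OC(C)(C)OC1=O | intermediate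
7 | 4-methylpenta-1,4-diene-1,3-dione (methacryloylketene) | CC(=C)C(=O)C=C=O | intermediate
8 | 3-hydroxy-4-(methoxycarbonyl)-2,5,6-trimethylphenyl 4-methyl-3-oxopent-4-enoate | COC(=O)c1c(C)c(C)c(OC(=O)CC(=O)C(C)=C)c(C)c1O | intermediate
9 | 3-hydroxy-4-(methoxycarbonyl)-2,5,6-trimethylphenyl 2-diazo-4-methyl-3-oxopent-4-enoate | COC(=O)c1c(C)c(C)c(OC(=O)C(=[N+]=[N-])C(=O)C(C)=C)c(C)c1O | intermediate
10 | 2-chloro-1,1-dimethoxyethane | COC(CCl)OC | starting material
11 | sodium methoxyacetylide | COC#[C-].[Na+] | intermediate
12 | 1-methoxyprop-1-yne | COC#CC | intermediate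
13 | 3-hydroxy-4-(methoxycarbonyl)-2,5,6-trimethylphenyl 3-methyl-2-(oxomethylidene)but-3-enoate (vinylketene) | COC(=O)c1c(C)c(C)c(OC(=O)C(=C=O)C(C)=C)c(C)c1O | intermediate
14 | 3-hydroxy-4-(methoxycarbonyl)-2,5,6-trimethylphenyl 2-methoxy-3-methyl-4-oxo-1-(prop-1-en-2-yl)cyclobut-2-ene-1-carboxylate (racemic) | COC(=O)c1c(C)c(C)c(OC(=O)C2(C(C)=C)C(=O)C(C)=C2OC)c(C)c1O | intermediate
15 | 3-hydroxy-4-(methoxycarbonyl)-2,5,6-trimethylphenyl (2Z)-3-methoxy-4-methyl-5-oxo-2-(prop-1-en-2-yl)penta-2,4-dienoate (dienylketene) | COC(=O)c1c(C)c(C)c(OC(=O)C(/C(C)=C)=C(OC)/C(C)=C=O)c(C)c1O | intermediate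
16 | 3-hydroxy-4-(methoxycarbonyl)-2,5,6-trimethylphenyl 6-methoxy-2,5-dimethyl-4-oxocyclohexa-1,5-diene-1-carboxylate | COC(=O)c1c(C)c(C)c(OC(=O)C2=C(C)CC(=O)C(C)=C2OC)c(C)c1O | intermediate
17 | 3-hydroxy-4-(methoxycarbonyl)-2,5,6-trimethylphenyl 4-hydroxy-2-methoxy-3,6-dimethylbenzoate | COC(=O)c1c(C)c(C)c(OC(=O)c2c(C)cc(O)c(C)c2OC)c(C)c1O | intermediate
18 | 3-hydroxy-4-(methoxycarbonyl)-2,5,6-trimethylphenyl 5-chloro-4-hydroxy-2-methoxy-3,6-dimethylbenzoate | COC(=O)c1c(C)c(C)c(OC(=O)c2c(C)c(Cl)c(O)c(C)c2OC)c(C)c1O | target

## Step count and risk

Total steps: 8. Longest linear sequence: 6 (steps 1, 2, 4, 5, 7, 8); steps 3 and 6 make the two side components.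

**Step 7 (key step, new method).** The most likely failures are:
- diversion of the ketene/ynol ether adduct into oxygen-closure pathways (onto the ester carbonyl at the zwitterion or at the dienylketene stage) in place of carbocyclization;
- capture of the ketene by the ring A hydroxyl or by the product phenol;
- dipolar cycloaddition of the electron-poor diazo group to the electron-rich alkyne before nitrogen is lost.

All three follow from placing an acceptor ester on the ketene carbon, which is the untested element.

Fallback by known chemistry, setting out from 1 and 3 and returning at 17: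
- 1 is benzylated at the non-chelated hydroxyl (BnBr, K2CO3, acetone) to methyl 4-(benzyloxy)-2-hydroxy-3,6-dimethylbenzoate F1.
- The chelated hydroxyl is methylated (MeI, K2CO3, DMF, 60 °C) to methyl 4-(benzyloxy)-2-methoxy-3,6-dimethylbenzoate F2.
- The hindered ester is saponified (KOH, DMSO/H2O, 100 °C) to 4-(benzyloxy)-2-methoxy-3,6-dimethylbenzoic acid F3.
- F3 is condensed with 3 through its mixed trifluoroacetic anhydride ((CF3CO)2O, toluene, rt) at the C4 hydroxyl to 3-hydroxy-4-(methoxycarbonyl)-2,5,6-trimethylphenyl 4-(benzyloxy)-2-methoxy-3,6-dimethylbenzoate F4.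
- Hydrogenolysis (H2, Pd/C, EtOAc) then gives 17, which enters step 8 unchanged.

**Step 4.** The risks are conjugate addition or polymerization at the unsubstituted terminus of the methacryloyl unit (in 6, 7 or 8), dimerization of the acylketene, and partial acylation at the chelated C2 hydroxyl.

Fallback, setting out from 3 and returning at 9 (it also bypasses step 5):
- 3 is acylated at the C4 hydroxyl with bromoacetyl bromide (NaHCO3, MeCN, 0 °C) to 3-hydroxy-4-(methoxycarbonyl)-2,5,6-trimethylphenyl 2-bromoacetate F5.
- F5 is converted with N,N'-ditosylhydrazine and DBU (THF, 0 °C) into 3-hydroxy-4-(methoxycarbonyl)-2,5,6-trimethylphenyl 2-diazoacetate F6.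
- DBU-catalysed aldol addition of F6 to methacrolein gives racemic 3-hydroxy-4-(methoxycarbonyl)-2,5,6-trimethylphenyl 2-diazo-3-hydroxy-4-methylpent-4-enoate F7.
- Oxidation of the allylic alcohol (2-iodoxybenzoic acid, DMSO, rt) gives 9.

**Step 8.** The risk is loss of site control in the halogenation: ipso attack on the fully substituted but electron-rich ring A, or a second chlorination of ring B with dearomatization.

Fallback, setting out from 1 and 3 and returning at 18, with the chlorine placed on the ring B fragment before the two rings are joined and an allyl ether in place of benzyl so that no hydrogenolysis is run beside the aryl chloride: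
- 1 is chlorinated at its only free position (SO2Cl2, Et2O, 0 °C) to methyl 5-chloro-2,4-dihydroxy-3,6-dimethylbenzoate F8.
- Allylation (allyl bromide, K2CO3, acetone) gives methyl 5-chloro-2-hydroxy-3,6-dimethyl-4-(prop-2-en-1-yloxy)benzoate F9.
- Methylation (MeI, K2CO3, DMF) gives methyl 5-chloro-2-methoxy-3,6-dimethyl-4-(prop-2-en-1-yloxy)benzoate F10.
- Saponification (KOH, DMSO/H2O) gives 5-chloro-2-methoxy-3,6-dimethyl-4-(prop-2-en-1-yloxy)benzoic acid F11.
- Condensation with 3 ((CF3CO)2O, toluene) gives 3-hydroxy-4-(methoxycarbonyl)-2,5,6-trimethylphenyl 5-chloro-2-methoxy-3,6-dimethyl-4-(prop-2-en-1-yloxy)benzoate F12.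
- Deallylation (Pd(PPh3)4 as a zerovalent palladium catalyst, morpholine, THF) gives 18.

## Further compounds

F1 | step 7 | methyl 4-(benzyloxy)-2-hydroxy-3,6-dimethylbenzoate | COC(=O)c1c(C)cc(OCc2ccccc2)c(C)c1O
F2 | step 7 | methyl 4-(benzyloxy)-2-methoxy-3,6-dimethylbenzoate | COC(=O)c1c(C)cc(OCc2ccccc2)c(C)c1OC
F3 | step 7 | 4-(benzyloxy)-2-methoxy-3,6-dimethylbenzoic acid | OC(=O)c1c(C)cc(OCc2ccccc2)c(C)c1OC
F4 | step 7 | 3-hydroxy-4-(methoxycarbonyl)-2,5,6-trimethylphenyl 4-(benzyloxy)-2-methoxy-3,6-dimethylbenzoate | COC(=O)c1c(C)c(C)c(OC(=O)c2c(C)cc(OCc3ccccc3)c(C)c2OC)c(C)c1O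
F5 | step 4 | 3-hydroxy-4-(methoxycarbonyl)-2,5,6-trimethylphenyl 2-bromoacetate | COC(=O)c1c(C)c(C)c(OC(=O)CBr)c(C)c1O
F6 | step 4 | 3-hydroxy-4-(methoxycarbonyl)-2,5,6-trimethylphenyl 2-diazoacetate | COC(=O)c1c(C)c(C)c(OC(=O)C=[N+]=[N-])c(C)c1O
F7 | step 4 | 3-hydroxy-4-(methoxycarbonyl)-2,5,6-trimethylphenyl 2-diazo-3-hydroxy-4-methylpent-4-enoate (racemic) | COC(=O)c1c(C)c(C)c(OC(=O)C(=[N+]=[N-])C(O)C(C)=C)c(C)c1O
F8 | step 8 | methyl 5-chloro-2,4-dihydroxy-3,6-dimethylbenzoate | COC(=O)c1c(C)c(Cl)c(O)c(C)c1O
F9 | step 8 | methyl 5-chloro-2-hydroxy-3,6-dimethyl-4-(prop-2-en-1-yloxy)benzoate | COC(=O)c1c(C)c(Cl)c(OCC=C)c(C)c1O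
F10 | step 8 | methyl 5-chloro-2-methoxy-3,6-dimethyl-4-(prop-2-en-1-yloxy)benzoate | COC(=O)c1c(C)c(Cl)c(OCC=C)c(C)c1OC
F11 | step 8 | 5-chloro-2-methoxy-3,6-dimethyl-4-(prop-2-en-1-yloxy)benzoic acid | OC(=O)c1c(C)c(Cl)c(OCC=C)c(C)c1OC
F12 | step 8 | 3-hydroxy-4-(methoxycarbonyl)-2,5,6-trimethylphenyl 5-chloro-2-methoxy-3,6-dimethyl-4-(prop-2-en-1-yloxy)benzoate | COC(=O)c1c(C)c(C)c(OC(=O)c2c(C)c(Cl)c(OCC=C)c(C)c2OC)c(C)c1O
A1 | alternative 1 | 4-(benzyloxy)-5-chloro-2-methoxy-3,6-dimethylbenzoic acid | OC(=O)c1c(C)c(Cl)c(OCc2ccccc2)c(C)c1OC
A2 | alternative 1 | 3-hydroxy-4-(methoxycarbonyl)-2,5,6-trimethylphenyl 4-(benzyloxy)-5-chloro-2-methoxy-3,6-dimethylbenzoate | COC(=O)c1c(C)c(C)c(OC(=O)c2c(C)c(Cl)c(OCc3ccccc3)c(C)c2OC)c(C)c1O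
A3 | alternative 2 | 6-(3,5-dioxohexan-2-yl)-2,2-dimethyl-4H-1,3-dioxin-4-one (racemic) | CC(=O)CC(=O)C(C)C1=CC(=O)OC(C)(C)O1
A4 | alternative 2 | 3-hydroxy-4-(methoxycarbonyl)-2,5,6-trimethylphenyl 2,4-dihydroxy-3,6-dimethylbenzoate | COC(=O)c1c(C)c(C)c(OC(=O)c2c(C)cc(O)c(C)c2O)c(C)c1O
A5 | alternative 3 | prop-1-yn-1-yl 4-(benzyloxy)-5-chloro-2-methoxy-3,6-dimethylbenzoate | CC#COC(=O)c1c(C)c(Cl)c(OCc2ccccc2)c(C)c1OC
A6 | alternative 3 | methyl (2E)-5-diazo-3-methyl-4-oxohex-2-enoate | COC(=O)/C=C(\C)C(=O)C(C)=[N+]=[N-]
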